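**Retrosynthetic overview**

1. Ring C (pyran) is closed last, by dehydrative attack of the tertiary C4 hydroxyl on ring D; before that, ring D (a trione made from phloroglucinol) is joined through C1′ by reductive Knoevenagel alkylation with a C5 aldehyde.
2. Ring B (nine-membered, C1–C9) comes from a five-to-nine radical expansion: a C7 radical adds to the C8 ketone of a bicyclo[3.2.0]heptan-2-one and the C3–C8 bond breaks; C9 is then epimerised to the trans fusion and C8 is methylenated.
3. The strategy rests on ring A: the cyclobutane C1–C9–C10–C11 carries CMe2 (C11) on C1, β to C8, and CH2 (C10) on C9, α to C8. This is the head-to-tail pattern of an excited cyclopentenone plus isobutylene; the [2+2] forms C9–C10 and C1–C11 on the face anti to the C3 substituent.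
4. The cyclopentenone (C8, C9, C1, C2, C3) is made by ring-closing metathesis of a dienone opened from a δ-lactone; C4 and C5 come from a Sharpless epoxidation and a vinyl-cuprate opening, C3 from lactone alkylation followed by kinetic protonation.
5. Order of ring formation: δ-lactone (temporary) → cyclopentenone → ring A → ring B (five to nine) → ring D attached → ring C.

Key step: step 14

Remark on the chemistry: atoms carry caryophyllane labels C1–C11 (ring A = C1, C9, C10, C11; ring B = C1–C9); C1′ is the CH2 between C5 and ring D; in ring D, Da bears C1′, Db is the enol carbon next to CMe2 and Df the chelated enol carbon next to the acyl-bearing carbon. Ring D and its precursors are drawn as one enol tautomer.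

**Route**

Step 1
Reactants: 1 tert-butyl(but-3-yn-1-yloxy)dimethylsilane
Product: 4 (E)-5-{[tert-butyl(dimethyl)silyl]oxy}-3-methylpent-2-en-1-ol, via alkenyl(dimethyl)alane 2 (not isolated), via lithium butyl(alkenyl)dimethylaluminate 3 (not isolated)
Conditions: Me3Al, Cp2ZrCl2 (20 mol%), CH2Cl2, 0 °C to rt; solvent switch to THF; n-BuLi, −78 °C; (CH2O)n, −78 °C to rt
Reagents that add atoms: trimethylaluminium C[Al](C)C; paraformaldehyde (as formaldehyde) C=O
Why: Zirconium-catalysed Negishi carboalumination adds CH3 and Al syn across the terminal alkyne (CH3 to the internal carbon, the future C4) and the aluminate passes the alkenyl group to formaldehyde with retention, so CH2OH (C1′) ends up cis to the methyl group, the E geometry that the later anti epoxide opening needs.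

Step 2
Reactants: 4 (E)-5-{[tert-butyl(dimethyl)silyl]oxy}-3-methylpent-2-en-1-ol
Product: 5 [(2R,3R)-3-(2-{[tert-butyl(dimethyl)silyl]oxy}ethyl)-3-methyloxiran-2-yl]methanol
Conditions: Ti(OiPr)4 (10 mol%), D-(−)-diethyl tartrate (12 mol%), t-BuOOH, 4 Å MS, CH2Cl2, −20 °C
Reagents that add atoms: tert-butyl hydroperoxide CC(C)(C)OO
Why: Sharpless asymmetric epoxidation of a trisubstituted E-allylic alcohol of the geraniol type, in which the D-(−)-tartrate catalyst should deliver oxygen to the face that gives the (2R,3R) epoxide and so fixes C4 absolutely and, after the inversion of step 3, C5.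

Step 3
Reactants: 5 [(2R,3R)-3-(2-{[tert-butyl(dimethyl)silyl]oxy}ethyl)-3-methyloxiran-2-yl]methanol
Product: 6 (2S,3R)-5-{[tert-butyl(dimethyl)silyl]oxy}-2-ethenyl-3-methylpentane-1,3-diol
Conditions: CH2=CHMgBr, CuI (20 mol%), THF, −40 to −10 °C
Reagents that add atoms: vinylmagnesium bromide C=C[Mg]Br
Why: Copper-catalysed SN2 opening of the 2,3-epoxy alcohol at C5, the only epoxide carbon that is not fully substituted, proceeds with inversion while the oxygen stays on C4, which gives the C4 (R)/C5 (S) pair of the target with the vinyl group as C6=C7.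

Step 4
Reactants: 6 (2S,3R)-5-{[tert-butyl(dimethyl)silyl]oxy}-2-ethenyl-3-methylpentane-1,3-diol
Product: 7 (2S,3R)-2-ethenyl-3-methylpentane-1,3,5-triol
Conditions: Bu4NF, THF, rt
Reagents that add atoms: none
Why: Fluoride cleavage of the primary silyl ether frees C8–OH for the oxidation that follows, and nothing else in the molecule reacts with fluoride.

Step 5
Reactants: 7 (2S,3R)-2-ethenyl-3-methylpentane-1,3,5-triol
Product: 10 (4R,5S)-5-ethenyl-4-hydroxy-4-methyloxan-2-one, via hydroxy aldehyde 8 (not isolated), via lactol 9 (not isolated)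
Conditions: TEMPO (20 mol%), PhI(OAc)2 (2.5 equiv), CH2Cl2, rt
Reagents that add atoms: none
Why: TEMPO/PhI(OAc)2 oxidative lactonisation of a 1,5-diol, in which the oxoammonium ion should oxidise the less hindered primary alcohol (C8–OH, two CH2 groups from the quaternary carbon, against C1′–OH on the branched C5), the hydroxy aldehyde closes to the six-membered lactol and this is oxidised to the δ-lactone, while the tertiary alcohol and the vinyl group are inert.

Step 6
Reactants: 10 (4R,5S)-5-ethenyl-4-hydroxy-4-methyloxan-2-one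
Product: 12 (4R,5S)-4-hydroxy-5-(2-hydroxyethyl)-4-methyloxan-2-one, via B-alkyl-9-borabicyclononane 11 (not isolated)
Conditions: 9-BBN, THF, 0 °C to rt; then H2O2, pH 7 phosphate buffer, 0 °C
Reagents that add atoms: hydrogen peroxide OO
Why: Anti-Markovnikov hydroboration–oxidation of the monosubstituted alkene puts the hydroxyl on C7, 9-BBN leaves the lactone alone and the buffered oxidation avoids its hydrolysis.

Step 7
Reactants: 12 (4R,5S)-4-hydroxy-5-(2-hydroxyethyl)-4-methyloxan-2-one
Product: 13 (4R,5S)-5-(2-{[tert-butyl(dimethyl)silyl]oxy}ethyl)-4-hydroxy-4-methyloxan-2-one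
Conditions: t-BuMe2SiCl, imidazole, CH2Cl2, 0 °C
Reagents that add atoms: tert-butyldimethylsilyl chloride CC(C)(C)[Si](C)(C)Cl
Why: Silylation is selective for the primary C7 hydroxyl because the tertiary C4–OH is too hindered, and that hydroxyl is needed free as its alkoxide in the next step.

Step 8
Reactants: 13 (4R,5S)-5-(2-{[tert-butyl(dimethyl)silyl]oxy}ethyl)-4-hydroxy-4-methyloxan-2-one
Product: 15 (3R,4S,5S)-5-(2-{[tert-butyl(dimethyl)silyl]oxy}ethyl)-4-hydroxy-4-methyl-3-(prop-2-en-1-yl)oxan-2-one, via dilithium enolate alkoxide 14 (not isolated)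
Conditions: LiN(iPr)2 (2.2 equiv), THF, −78 to −40 °C; CH2=CHCH2Br (1.1 equiv), DMPU, −78 to −40 °C
Reagents that add atoms: allyl bromide C=CCBr
Why: Alkylation of the dianion of a β-hydroxy lactone, in which the alkoxide cannot be eliminated and the enolate should react on the face anti to the pseudo-axial lithium alkoxide on C4, so the allyl group (C2, C1 and a terminal CH2) is expected to enter trans to the C4 oxygen, the C3 epimer of what is needed.

Step 9
Reactants: 15 (3R,4S,5S)-5-(2-{[tert-butyl(dimethyl)silyl]oxy}ethyl)-4-hydroxy-4-methyl-3-(prop-2-en-1-yl)oxan-2-one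
Product: 17 (3S,4S,5S)-5-(2-{[tert-butyl(dimethyl)silyl]oxy}ethyl)-4-hydroxy-4-methyl-3-(prop-2-en-1-yl)oxan-2-one, via dilithium enolate alkoxide 16 (not isolated)
Conditions: LiN(iPr)2 (2.3 equiv), THF, −78 to −30 °C; then AcOH in THF, −78 °C
Reagents that add atoms: none
Why: Re-enolisation and kinetic protonation deliver the proton to the same open face (anti to the C4 oxygen), which should turn the allyl group cis to the hydroxyl and equatorial, the arrangement the chair lactone also prefers, and so set C3 (S).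

Step 10
Reactants: 17 (3S,4S,5S)-5-(2-{[tert-butyl(dimethyl)silyl]oxy}ethyl)-4-hydroxy-4-methyl-3-(prop-2-en-1-yl)oxan-2-one
Product: 18 (2S)-2-[(2S,3S)-5-{[tert-butyl(dimethyl)silyl]oxy}-2-hydroxy-3-(hydroxymethyl)pentan-2-yl]-N-methoxy-N-methylpent-4-enamide
Conditions: MeNH(OMe)·HCl, AlMe3, CH2Cl2, 0 °C to rt
Reagents that add atoms: N,O-dimethylhydroxylamine hydrochloride CNOC.Cl
Why: Aluminium-amide aminolysis of the lactone (Weinreb amide formation) frees C1′–OH and turns C8 into an acyl donor without enolising C3.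

Step 11
Reactants: 18 (2S)-2-[(2S,3S)-5-{[tert-butyl(dimethyl)silyl]oxy}-2-hydroxy-3-(hydroxymethyl)pentan-2-yl]-N-methoxy-N-methylpent-4-enamide
Product: 19 (2S)-2-[(4S,5S)-5-(2-{[tert-butyl(dimethyl)silyl]oxy}ethyl)-2,2,4-trimethyl-1,3-dioxan-4-yl]-N-methoxy-N-methylpent-4-enamide
Conditions: Me2C(OMe)2, PPTS (cat.), CH2Cl2, rt
Reagents that add atoms: 2,2-dimethoxypropane COC(C)(C)OC
Why: Acid-catalysed ketalisation ties C1′–OH and the tertiary C4–OH into a six-membered acetonide before the ketone is made, so that a free β-hydroxy ketone (retro-aldol, oxa-Michael addition) never exists.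

Step 12
Reactants: 19 (2S)-2-[(4S,5S)-5-(2-{[tert-butyl(dimethyl)silyl]oxy}ethyl)-2,2,4-trimethyl-1,3-dioxan-4-yl]-N-methoxy-N-methylpent-4-enamide
Product: 20 (4S)-4-[(4S,5S)-5-(2-{[tert-butyl(dimethyl)silyl]oxy}ethyl)-2,2,4-trimethyl-1,3-dioxan-4-yl]hepta-1,6-dien-3-one
Conditions: CH2=CHMgBr, THF, −20 to 0 °C; cold aqueous citric acid quench
Reagents that add atoms: vinylmagnesium bromide C=C[Mg]Br
Why: Weinreb ketone synthesis, in which the chelated tetrahedral adduct survives until the acidic quench, which prevents a second addition and keeps base and the liberated amine away from the enone and from C3.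

Step 13
Reactants: 20 (4S)-4-[(4S,5S)-5-(2-{[tert-butyl(dimethyl)silyl]oxy}ethyl)-2,2,4-trimethyl-1,3-dioxan-4-yl]hepta-1,6-dien-3-one
Product: 21 (5S)-5-[(4S,5S)-5-(2-{[tert-butyl(dimethyl)silyl]oxy}ethyl)-2,2,4-trimethyl-1,3-dioxan-4-yl]cyclopent-2-en-1-one
Conditions: second-generation Grubbs catalyst RuCl2(=CHPh)(PCy3)(H2IMes) (5 mol%), CH2Cl2 (5 mM), 40 °C
Reagents that add atoms: none
Why: Ring-closing metathesis of the vinyl ketone with the allyl group (loss of ethylene) gives the 5-substituted cyclopent-2-enone under neutral conditions, so the base-sensitive C3 is not epimerised.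

Step 14
Reactants: 21 (5S)-5-[(4S,5S)-5-(2-{[tert-butyl(dimethyl)silyl]oxy}ethyl)-2,2,4-trimethyl-1,3-dioxan-4-yl]cyclopent-2-en-1-one; 22 2-methylprop-1-ene (isobutylene)
Product: 23 (1R,3S,5R)-3-[(4S,5S)-5-(2-{[tert-butyl(dimethyl)silyl]oxy}ethyl)-2,2,4-trimethyl-1,3-dioxan-4-yl]-6,6-dimethylbicyclo[3.2.0]heptan-2-one
Conditions: hν (Hg lamp, λ > 340 nm), isobutylene (large excess, condensed), CH2Cl2, −70 °C
Reagents that add atoms: none
Why: Irradiation into the n,π* band and intersystem crossing give the enone triplet, which forms an exciplex and then a triplet 1,4-biradical with isobutylene that closes after spin inversion; this is the enone–alkene [2+2] photocycloaddition, known for cyclopent-2-enone and isobutylene themselves. Ring A closes by two-bond cycloaddition across C9=C1 (C9–C10 and C1–C11), and on a five-membered enone only the cis fusion can form. The excited enone has reversed polarity (C1 electron-rich), so C1 should pair with the CMe2 terminus and C9 with CH2, the head-to-tail orientation; low temperature and a large excess of alkene should suppress head-to-head and hydrogen-transfer products. C1 (R) is set by approach of the alkene to the face anti to the quaternary dioxanyl group on C3 (S), and C9 is set cis to C1 by the ring fusion and is corrected in step 18. The step therefore needs regiochemical and facial selectivity: the first comes from excited-state polarity, the second from the C3 substituent, whose configuration was fixed in step 9 and has been kept from base since. Light above 340 nm and the absence of ring D avoid a competing chromophore and secondary α-cleavage of the product ketone.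

Step 15
Reactants: 23 (1R,3S,5R)-3-[(4S,5S)-5-(2-{[tert-butyl(dimethyl)silyl]oxy}ethyl)-2,2,4-trimethyl-1,3-dioxan-4-yl]-6,6-dimethylbicyclo[3.2.0]heptan-2-one
Product: 24 (1R,3S,5R)-3-[(4S,5S)-5-(2-hydroxyethyl)-2,2,4-trimethyl-1,3-dioxan-4-yl]-6,6-dimethylbicyclo[3.2.0]heptan-2-one
Conditions: HF·pyridine, pyridine, THF, 0 °C
Reagents that add atoms: none
Why: Buffered fluoride desilylation is not basic, so the acetonide and C3 (α to the ketone and β to an alkoxy group) are untouched.

Step 16
Reactants: 24 (1R,3S,5R)-3-[(4S,5S)-5-(2-hydroxyethyl)-2,2,4-trimethyl-1,3-dioxan-4-yl]-6,6-dimethylbicyclo[3.2.0]heptan-2-one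
Product: 25 (1R,3S,5R)-3-[(4S,5S)-5-(2-iodoethyl)-2,2,4-trimethyl-1,3-dioxan-4-yl]-6,6-dimethylbicyclo[3.2.0]heptan-2-one
Conditions: I2, PPh3, imidazole, CH2Cl2, 0 °C to rt
Reagents that add atoms: iodine II
Why: Appel-type iodination converts the primary C7 alcohol into the iodide by SN2 displacement of the alkoxyphosphonium ion under nearly neutral conditions.

Step 17
Reactants: 25 (1R,3S,5R)-3-[(4S,5S)-5-(2-iodoethyl)-2,2,4-trimethyl-1,3-dioxan-4-yl]-6,6-dimethylbicyclo[3.2.0]heptan-2-one
Product: 26 acetonide of (1R,4R,5S,9R)-4-hydroxy-5-(hydroxymethyl)-4,11,11-trimethylbicyclo[7.2.0]undecan-8-one (cis-fused)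
Conditions: Bu3SnH (1.5 equiv, syringe pump), AIBN (0.3 equiv), benzene (3 mM), 80 °C
Reagents that add atoms: none
Why: Proposed new method: iodine abstraction gives the primary C7 radical, which adds 6-exo to the C8 carbonyl (ring C7–C6–C5–C4–C3–C8), and the resulting alkoxy radical should cleave C3–C8 rather than revert to the primary radical or cleave C8–C9 (which would give a cyclobutyl radical), because this scission forms a secondary radical next to the fully substituted C4 and opens the strained five-membered ring of the bicyclo[3.2.0] unit; the C3 radical is then reduced by Bu3SnH, so five ring atoms become nine and C3 becomes CH2; the closest known reactions are the Dowd–Beckwith expansion of α-(ω-haloalkyl) β-keto esters and the ester-free radical expansion of fused cyclobutanones.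

Step 18
Reactants: 26 acetonide of (1R,4R,5S,9R)-4-hydroxy-5-(hydroxymethyl)-4,11,11-trimethylbicyclo[7.2.0]undecan-8-one (cis-fused)
Product: 27 acetonide of (1R,4R,5S,9S)-4-hydroxy-5-(hydroxymethyl)-4,11,11-trimethylbicyclo[7.2.0]undecan-8-one (trans-fused)
Conditions: KOtBu (0.3 equiv), t-BuOH–THF, rt
Reagents that add atoms: none
Why: Base-catalysed epimerisation at C9 through the enolate should lead to the trans ring fusion, which is the thermodynamically preferred one in a bicyclo[7.2.0]undecan-8-one, and so sets C9 (S) relative to the fixed C1 (R).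

Step 19
Reactants: 27 acetonide of (1R,4R,5S,9S)-4-hydroxy-5-(hydroxymethyl)-4,11,11-trimethylbicyclo[7.2.0]undecan-8-one (trans-fused)
Product: 28 acetonide of (1R,4R,5S,9S)-5-(hydroxymethyl)-4,11,11-trimethyl-8-methylidenebicyclo[7.2.0]undecan-4-ol
Conditions: Ph3PCH3Br, KOtBu, toluene, 80 °C
Reagents that add atoms: methyltriphenylphosphonium bromide C[P+](c1ccccc1)(c1ccccc1)c1ccccc1.[Br-]
Why: Wittig methylenation of the C8 ketone installs the exocyclic CH2, and any enolisation under the basic ylide conditions only returns the favoured trans fusion.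

Step 20
Reactants: 28 acetonide of (1R,4R,5S,9S)-5-(hydroxymethyl)-4,11,11-trimethyl-8-methylidenebicyclo[7.2.0]undecan-4-ol
Product: 29 (1R,4R,5S,9S)-5-(hydroxymethyl)-4,11,11-trimethyl-8-methylidenebicyclo[7.2.0]undecan-4-ol
Conditions: PPTS, MeOH, 40 °C
Reagents that add atoms: none
Why: Mild acid-catalysed transketalisation to methanol removes the acetonide without isomerising the 1,1-disubstituted alkene or ionising the tertiary alcohol.

Step 21
Reactants: 29 (1R,4R,5S,9S)-5-(hydroxymethyl)-4,11,11-trimethyl-8-methylidenebicyclo[7.2.0]undecan-4-ol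
Product: 30 (1R,4R,5R,9S)-4-hydroxy-4,11,11-trimethyl-8-methylidenebicyclo[7.2.0]undecane-5-carbaldehyde
Conditions: TEMPO (10 mol%), PhI(OAc)2 (1.2 equiv), CH2Cl2, rt
Reagents that add atoms: none
Why: TEMPO/PhI(OAc)2 oxidation takes the primary C1′ alcohol to the aldehyde under neutral conditions that leave the tertiary alcohol, the alkene and the C5 stereocentre alone (the descriptor changes only through ligand priorities).

Step 22
Reactants: 31 benzene-1,3,5-triol (phloroglucinol); 32 2-methylpropanoyl chloride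
Product: 33 2-methyl-1-(2,4,6-trihydroxyphenyl)propan-1-one
Conditions: AlCl3, PhNO2, 65 °C
Reagents that add atoms: none
Why: Friedel–Crafts acylation of the symmetric, electron-rich arene gives the mono-acylphloroglucinol, the product ketone being deactivated towards a second acylation.

Step 23
Reactants: 33 2-methyl-1-(2,4,6-trihydroxyphenyl)propan-1-one
Product: 35 3,5-dihydroxy-6,6-dimethyl-2-(2-methylpropanoyl)cyclohexa-2,4-dien-1-one, via 3-C-methyl acylphloroglucinol 34 (not isolated)
Conditions: NaOMe (3 equiv), MeI (2.2 equiv), MeOH, 0 °C to rt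
Reagents that add atoms: iodomethane CI
Why: Base-mediated double C-methylation of the phenoxide at one ring carbon dearomatises the acylphloroglucinol to the gem-dimethyl trione, which leaves a single nucleophilic ring CH (Da).

Step 24
Reactants: 30 (1R,4R,5R,9S)-4-hydroxy-4,11,11-trimethyl-8-methylidenebicyclo[7.2.0]undecane-5-carbaldehyde; 35 3,5-dihydroxy-6,6-dimethyl-2-(2-methylpropanoyl)cyclohexa-2,4-dien-1-one
Product: 37 3,5-dihydroxy-4-{[(1R,4R,5S,9S)-4-hydroxy-4,11,11-trimethyl-8-methylidenebicyclo[7.2.0]undecan-5-yl]methyl}-6,6-dimethyl-2-(2-methylpropanoyl)cyclohexa-2,4-dien-1-one, via alkylidene trione 36 (not isolated)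
Conditions: L-proline (20 mol%), Hantzsch ester (1.2 equiv), CH2Cl2, rt
Reagents that add atoms: none
Why: Organocatalytic three-component reductive alkylation, in which Knoevenagel condensation at the only ring CH of the trione (Da) is followed in the flask by conjugate reduction of the alkylidene by the Hantzsch ester, forms the C1′–Da bond without O-alkylation.

Step 25
Reactants: 37 3,5-dihydroxy-4-{[(1R,4R,5S,9S)-4-hydroxy-4,11,11-trimethyl-8-methylidenebicyclo[7.2.0]undecan-5-yl]methyl}-6,6-dimethyl-2-(2-methylpropanoyl)cyclohexa-2,4-dien-1-one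
Product: 38 target CNP0497637.2
Conditions: PPTS (20 mol%), 4 Å MS, toluene, 80 °C
Reagents that add atoms: none
Why: Acid-catalysed cyclodehydration (intramolecular vinylogous esterification) in which the C4 hydroxyl adds to Db, the enol carbon next to CMe2, because the other enol (Df) is held in the hydrogen-bonded chelate with the acyl group, and the hemiketal loses water to close ring C without ever breaking the C4–O bond, so C4 keeps its configuration.

**Compound list**

1 | tert-butyl(but-3-yn-1-yloxy)dimethylsilane | C#CCCO[Si](C)(C)C(C)(C)C | starting material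
2 | (E)-[4-{[tert-butyl(dimethyl)silyl]oxy}-2-methylbut-1-en-1-yl]dimethylalane | C[Al](C)/C=C(\C)CCO[Si](C)(C)C(C)(C)C | intermediate (not isolated)
3 | lithium butyl[(E)-4-{[tert-butyl(dimethyl)silyl]oxy}-2-methylbut-1-en-1-yl]dimethylaluminate | [Li+].CCCC[Al-](C)(C)/C=C(\C)CCO[Si](C)(C)C(C)(C)C | intermediate (not isolated)
4 | (E)-5-{[tert-butyl(dimethyl)silyl]oxy}-3-methylpent-2-en-1-ol | OC/C=C(\C)CCO[Si](C)(C)C(C)(C)C | intermediate
5 | [(2R,3R)-3-(2-{[tert-butyl(dimethyl)silyl]oxy}ethyl)-3-methyloxiran-2-yl]methanol | OC[C@H]1O[C@]1(C)CCO[Si](C)(C)C(C)(C)C | intermediate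
6 | (2S,3R)-5-{[tert-butyl(dimethyl)silyl]oxy}-2-ethenyl-3-methylpentane-1,3-diol | OC[C@H](C=C)[C@](C)(O)CCO[Si](C)(C)C(C)(C)C | intermediate
7 | (2S,3R)-2-ethenyl-3-methylpentane-1,3,5-triol | OC[C@H](C=C)[C@](C)(O)CCO | intermediate
8 | (3R,4S)-3-hydroxy-4-(hydroxymethyl)-3-methylhex-5-enal | O=CC[C@@](C)(O)[C@@H](C=C)CO | intermediate (not isolated)
9 | (4R,5S)-5-ethenyl-4-methyloxane-2,4-diol (lactol, both anomers) | OC1C[C@@](C)(O)[C@@H](C=C)CO1 | intermediate (not isolated)
10 | (4R,5S)-5-ethenyl-4-hydroxy-4-methyloxan-2-one | O=C1C[C@@](C)(O)[C@@H](C=C)CO1 | intermediate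
11 | (4R,5S)-5-[2-(9-borabicyclo[3.3.1]nonan-9-yl)ethyl]-4-hydroxy-4-methyloxan-2-one | O=C1C[C@@](C)(O)[C@@H](CCB2C3CCCC2CCC3)CO1 | intermediate (not isolated)
12 | (4R,5S)-4-hydroxy-5-(2-hydroxyethyl)-4-methyloxan-2-one | O=C1C[C@@](C)(O)[C@@H](CCO)CO1 | intermediate
13 | (4R,5S)-5-(2-{[tert-butyl(dimethyl)silyl]oxy}ethyl)-4-hydroxy-4-methyloxan-2-one | O=C1C[C@@](C)(O)[C@@H](CCO[Si](C)(C)C(C)(C)C)CO1 | intermediate
14 | dilithium enolate alkoxide of 13 | [Li+].[Li+].[O-]C1=C[C@@](C)([O-])[C@@H](CCO[Si](C)(C)C(C)(C)C)CO1 | intermediate (not isolated)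
15 | (3R,4S,5S)-5-(2-{[tert-butyl(dimethyl)silyl]oxy}ethyl)-4-hydroxy-4-methyl-3-(prop-2-en-1-yl)oxan-2-one | O=C1[C@H](CC=C)[C@@](C)(O)[C@@H](CCO[Si](C)(C)C(C)(C)C)CO1 | intermediate
16 | dilithium enolate alkoxide of 15 | [Li+].[Li+].[O-]C1=C(CC=C)[C@@](C)([O-])[C@@H](CCO[Si](C)(C)C(C)(C)C)CO1 | intermediate (not isolated)
17 | (3S,4S,5S)-5-(2-{[tert-butyl(dimethyl)silyl]oxy}ethyl)-4-hydroxy-4-methyl-3-(prop-2-en-1-yl)oxan-2-one | O=C1[C@@H](CC=C)[C@@](C)(O)[C@@H](CCO[Si](C)(C)C(C)(C)C)CO1 | intermediate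
18 | (2S)-2-[(2S,3S)-5-{[tert-butyl(dimethyl)silyl]oxy}-2-hydroxy-3-(hydroxymethyl)pentan-2-yl]-N-methoxy-N-methylpent-4-enamide | CON(C)C(=O)[C@@H](CC=C)[C@@](C)(O)[C@@H](CCO[Si](C)(C)C(C)(C)C)CO | intermediate
19 | (2S)-2-[(4S,5S)-5-(2-{[tert-butyl(dimethyl)silyl]oxy}ethyl)-2,2,4-trimethyl-1,3-dioxan-4-yl]-N-methoxy-N-methylpent-4-enamide | CON(C)C(=O)[C@@H](CC=C)[C@@]1(C)OC(C)(C)OC[C@@H]1CCO[Si](C)(C)C(C)(C)C | intermediate
20 | (4S)-4-[(4S,5S)-5-(2-{[tert-butyl(dimethyl)silyl]oxy}ethyl)-2,2,4-trimethyl-1,3-dioxan-4-yl]hepta-1,6-dien-3-one | C=CC(=O)[C@@H](CC=C)[C@@]1(C)OC(C)(C)OC[C@@H]1CCO[Si](C)(C)C(C)(C)C | intermediate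
21 | (5S)-5-[(4S,5S)-5-(2-{[tert-butyl(dimethyl)silyl]oxy}ethyl)-2,2,4-trimethyl-1,3-dioxan-4-yl]cyclopent-2-en-1-one | O=C1C=CC[C@H]1[C@@]2(C)OC(C)(C)OC[C@@H]2CCO[Si](C)(C)C(C)(C)C | intermediate
22 | 2-methylprop-1-ene (isobutylene) | C=C(C)C | starting material
23 | (1R,3S,5R)-3-[(4S,5S)-5-(2-{[tert-butyl(dimethyl)silyl]oxy}ethyl)-2,2,4-trimethyl-1,3-dioxan-4-yl]-6,6-dimethylbicyclo[3.2.0]heptan-2-one | O=C1[C@H]([C@@]3(C)OC(C)(C)OC[C@@H]3CCO[Si](C)(C)C(C)(C)C)C[C@@H]2[C@H]1CC2(C)C | intermediate
24 | (1R,3S,5R)-3-[(4S,5S)-5-(2-hydroxyethyl)-2,2,4-trimethyl-1,3-dioxan-4-yl]-6,6-dimethylbicyclo[3.2.0]heptan-2-one | O=C1[C@H]([C@@]3(C)OC(C)(C)OC[C@@H]3CCO)C[C@@H]2[C@H]1CC2(C)C | intermediate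
25 | (1R,3S,5R)-3-[(4S,5S)-5-(2-iodoethyl)-2,2,4-trimethyl-1,3-dioxan-4-yl]-6,6-dimethylbicyclo[3.2.0]heptan-2-one | O=C1[C@H]([C@@]3(C)OC(C)(C)OC[C@@H]3CCI)C[C@@H]2[C@H]1CC2(C)C | intermediate
26 | acetonide of (1R,4R,5S,9R)-4-hydroxy-5-(hydroxymethyl)-4,11,11-trimethylbicyclo[7.2.0]undecan-8-one (cis-fused) | O=C1CC[C@H]3COC(C)(C)O[C@]3(C)CC[C@@H]2[C@H]1CC2(C)C | intermediate
27 | acetonide of (1R,4R,5S,9S)-4-hydroxy-5-(hydroxymethyl)-4,11,11-trimethylbicyclo[7.2.0]undecan-8-one (trans-fused) | O=C1CC[C@H]3COC(C)(C)O[C@]3(C)CC[C@@H]2[C@@H]1CC2(C)C | intermediate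
28 | acetonide of (1R,4R,5S,9S)-5-(hydroxymethyl)-4,11,11-trimethyl-8-methylidenebicyclo[7.2.0]undecan-4-ol | C=C1CC[C@H]3COC(C)(C)O[C@]3(C)CC[C@@H]2[C@@H]1CC2(C)C | intermediate
29 | (1R,4R,5S,9S)-5-(hydroxymethyl)-4,11,11-trimethyl-8-methylidenebicyclo[7.2.0]undecan-4-ol | C=C1CC[C@@H](CO)[C@](C)(O)CC[C@@H]2[C@@H]1CC2(C)C | intermediate
30 | (1R,4R,5R,9S)-4-hydroxy-4,11,11-trimethyl-8-methylidenebicyclo[7.2.0]undecane-5-carbaldehyde | C=C1CC[C@@H](C=O)[C@](C)(O)CC[C@@H]2[C@@H]1CC2(C)C | intermediate
31 | benzene-1,3,5-triol (phloroglucinol) | Oc1cc(O)cc(O)c1 | starting material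
32 | 2-methylpropanoyl chloride | CC(C)C(Cl)=O | starting material
33 | 2-methyl-1-(2,4,6-trihydroxyphenyl)propan-1-one | CC(C)C(=O)c1c(O)cc(O)cc1O | intermediate
34 | 2-methyl-1-(2,4,6-trihydroxy-3-methylphenyl)propan-1-one | CC(C)C(=O)c1c(O)cc(O)c(C)c1O | intermediate (not isolated)
35 | 3,5-dihydroxy-6,6-dimethyl-2-(2-methylpropanoyl)cyclohexa-2,4-dien-1-one (enol form of 2-isobutyryl-4,4-dimethylcyclohexane-1,3,5-trione) | CC(C)C(=O)C1=C(O)C=C(O)C(C)(C)C1=O | intermediate
36 | Knoevenagel adduct of 30 and 35 (C1′H=Da alkylidene trione, alkene geometry open) | C=C1CC[C@@H](C=C3C(=O)C(C)(C)C(=O)C(C(=O)C(C)C)=C3O)[C@](C)(O)CC[C@@H]2[C@@H]1CC2(C)C | intermediate (not isolated)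
37 | 3,5-dihydroxy-4-{[(1R,4R,5S,9S)-4-hydroxy-4,11,11-trimethyl-8-methylidenebicyclo[7.2.0]undecan-5-yl]methyl}-6,6-dimethyl-2-(2-methylpropanoyl)cyclohexa-2,4-dien-1-one | C=C1CC[C@@H](CC3=C(O)C(C)(C)C(=O)C(C(=O)C(C)C)=C3O)[C@](C)(O)CC[C@@H]2[C@@H]1CC2(C)C | intermediate
38 | CNP0497637.2 (rings A–D; C1 R, C4 R, C5 S, C9 S) | C=C1CC[C@H]2CC3=C(O[C@]2(C)CC[C@@H]2[C@@H]1CC2(C)C)C(C)(C)C(=O)C(C(=O)C(C)C)=C3O | target

**Step count**

Total: 25 steps. Longest linear sequence: 23 steps (steps 1–21, 24 and 25); steps 22 and 23 make the ring D fragment.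

**Steps most likely to fail**

1. Step 17 (Proposed new method). The C7 radical may be reduced, or may take the activated hydrogen from C3 by 1,5-transfer, before it adds to the ketone; the alkoxy radical may also revert or fragment towards C9 instead of C3. The fallback uses known chemistry and separates C–C bond formation from fragmentation. It sets out from iodide 25: a Barbier cyclisation with SmI2 in THF–HMPA closes the C7–C8 bond from the face of the C3 substituent and gives the tricyclic tertiary alcohol F1. Its hypoiodite, formed with PhI(OAc)2 and I2 under visible light (Suárez fragmentation), gives the alkoxy radical directly; cleavage of C3–C8 and iodine capture give the 3-iodo nine-membered ketone F2. Bu3SnH with AIBN removes the iodine, and the sequence comes back to the route at ketone 26.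

2. Step 14. Facial discrimination by the C3 substituent, which sits two atoms from the reacting carbons, may be incomplete, and head-to-head or hydrogen-transfer products may compete. The fallback makes the cycloaddition intramolecular, so the regiochemistry is fixed by the tether and isobutylene and the metathesis are no longer needed. It sets out from lactone 13: alkylation of the dianion with 3-methylbut-2-enyl bromide gives the trans 3-prenyl lactone F3, and re-enolisation with LiN(iPr)2 and protonation as in step 9 gives the cis 3-prenyl lactone F4. Aminolysis with AlMe3 and MeNH(OMe)·HCl gives the hydroxy Weinreb amide F5, Me2C(OMe)2 with PPTS gives the acetonide F6, and CH2=CHMgBr gives the 1,6-dien-3-one F7. Irradiation of this dienone (λ > 300 nm) should bond C9 to C1 first (five-membered ring, C3 substituent pseudo-equatorial) and then C10 to C11. This comes back to the route at photoadduct 23.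

3. Step 25. Under acid the tertiary C4 alcohol may ionise or eliminate before it adds to the hindered Db carbon, which would lose the C4 configuration, or the wrong enol carbon may be attacked. The fallback replaces the dehydration by an addition–elimination on an activated enol, with no acid. It sets out from alkylated trione 37: sulfonylation of the free, more acidic enol on the CMe2 side with TsCl and Et3N at low temperature gives the enol tosylate F8. NaH in THF then forms the C4 alkoxide, which displaces the sulfonate at Db by conjugate addition–elimination. This comes back to the route at target 38.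

**Further compounds**

F1 | step 17 | tricyclic tertiary alcohol from C7–C8 closure (C8–OH; cyclohexane C3–C4–C5–C6–C7–C8 cis-fused to the bicyclo[3.2.0]heptane; acetonide intact) | O[C@@]12CC[C@H]3COC(C)(C)O[C@]3(C)[C@@H]1C[C@@H]4[C@H]2CC4(C)C
F2 | step 17 | acetonide of (1R,4S,5S,9R)-4-hydroxy-5-(hydroxymethyl)-3-iodo-4,11,11-trimethylbicyclo[7.2.0]undecan-8-one (C3 epimers) | O=C1CC[C@H]3COC(C)(C)O[C@]3(C)C(I)C[C@@H]2[C@H]1CC2(C)C
F3 | step 14 | (3R,4S,5S)-5-(2-{[tert-butyl(dimethyl)silyl]oxy}ethyl)-4-hydroxy-4-methyl-3-(3-methylbut-2-en-1-yl)oxan-2-one | O=C1[C@H](CC=C(C)C)[C@@](C)(O)[C@@H](CCO[Si](C)(C)C(C)(C)C)CO1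
F4 | step 14 | (3S,4S,5S)-5-(2-{[tert-butyl(dimethyl)silyl]oxy}ethyl)-4-hydroxy-4-methyl-3-(3-methylbut-2-en-1-yl)oxan-2-one | O=C1[C@@H](CC=C(C)C)[C@@](C)(O)[C@@H](CCO[Si](C)(C)C(C)(C)C)CO1
F5 | step 14 | (2S)-2-[(2S,3S)-5-{[tert-butyl(dimethyl)silyl]oxy}-2-hydroxy-3-(hydroxymethyl)pentan-2-yl]-N-methoxy-N,5-dimethylhex-4-enamide | CON(C)C(=O)[C@@H](CC=C(C)C)[C@@](C)(O)[C@@H](CCO[Si](C)(C)C(C)(C)C)CO
F6 | step 14 | (2S)-2-[(4S,5S)-5-(2-{[tert-butyl(dimethyl)silyl]oxy}ethyl)-2,2,4-trimethyl-1,3-dioxan-4-yl]-N-methoxy-N,5-dimethylhex-4-enamide | CON(C)C(=O)[C@@H](CC=C(C)C)[C@@]1(C)OC(C)(C)OC[C@@H]1CCO[Si](C)(C)C(C)(C)C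
F7 | step 14 | (4S)-4-[(4S,5S)-5-(2-{[tert-butyl(dimethyl)silyl]oxy}ethyl)-2,2,4-trimethyl-1,3-dioxan-4-yl]-7-methylocta-1,6-dien-3-one | C=CC(=O)[C@@H](CC=C(C)C)[C@@]1(C)OC(C)(C)OC[C@@H]1CCO[Si](C)(C)C(C)(C)C
F8 | step 25 | enol 4-methylbenzenesulfonate of 37 at the Db oxygen | C=C1CC[C@@H](CC3=C(OS(=O)(=O)c4ccc(C)cc4)C(C)(C)C(=O)C(C(=O)C(C)C)=C3O)[C@](C)(O)CC[C@@H]2[C@@H]1CC2(C)C
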